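**Retrosynthetic overview** (guaiane numbering; primes = dienophile-derived half)
1. The norbornene is made last by an endo Diels–Alder cross-dimerization (C2–C2′, C5–C3′) of two C6-epimeric guaianolide cyclopentadienes: trans-lactone monomer 11 as diene, cis-lactone monomer 15 as dienophile.
2. In each monomer the seven-membered ring is closed at C1–C10 by a Lewis-acid Prins/ene cyclization of the cyclopentadiene onto a methyl ketone.
3. Before that, the C5–C6 bond and lactone come from a Ni/Cr-catalysed coupling of dienyl triflate 7 with keto aldehyde 4; the ligand enantiomer sets C6 (R ligand gives trans, S gives cis).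
4. Aldehyde 4 comes from methyl methacrylate (Rh hydroformylation, C11) and methyl vinyl ketone (enamine Michael addition, C7); triflate 7 comes from 2-methylcyclopentenone.
5. Ring order: lactone, then seven-membered ring (five-membered ring carried from 7), then norbornene.

Assumption: the target is taken exactly as the SMILES is written, i.e. a trans-fused lactone in the diene-derived half and a cis-fused lactone (C6′ epimer of the usual absinthin drawing) in the dienophile-derived half.

Abbreviations: L = N-[2-(4-isopropyl-4,5-dihydrooxazol-2-yl)-6-methoxyphenyl]methanesulfonamide (either enantiomer); dmp = 2,9-dimethyl-1,10-phenanthroline; PPTS = pyridinium p-toluenesulfonate.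

**Step 1**
Reactants: 1 methyl methacrylate
Product: 2 methyl (2S)-2-methyl-4-oxobutanoate
Conditions: Rh(acac)(CO)2 (0.5 mol %), enantiopure 1,2-bis(tert-butylmethylphosphino)benzene (1 mol %), CO/H2 (1:5, 10 bar), toluene, 90 °C
Reagents that add atoms: carbon monoxide, [C-]#[O+]
Why: Rhodium-catalysed asymmetric hydroformylation puts the formyl group on the CH2 terminus (a quaternary aldehyde is disfavoured) and the P-stereogenic bisphosphine controls the face of hydride delivery to C11, the ligand enantiomer being chosen to give the (S)-ester.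

**Step 2**
Reactants: 2 methyl (2S)-2-methyl-4-oxobutanoate; 3 methyl vinyl ketone
Product: 4 methyl (2S,3S)-3-formyl-2-methyl-6-oxoheptanoate
Conditions: (S)-α,α-diphenylprolinol methyl ether (5 mol %), ethyl 3,4-dihydroxybenzoate (20 mol %), neat, 4 °C
Reagents that add atoms: none
Why: Enamine-catalysed Michael addition in which the enone attacks the (E)-enamine on the face opposite the diphenylmethoxymethyl group, setting C7 (S) under catalyst control next to the existing C11 centre.

**Step 3**
Reactants: 5 2-methylcyclopent-2-en-1-one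
Product: 7 3-methylcyclopenta-1,3-dien-2-yl trifluoromethanesulfonate, via lithium dienolate 6 (not isolated)
Conditions: LiN(iPr)2, THF, −78 °C; then PhNTf2, −78 to 0 °C; used at once, kept cold
Reagents that add atoms: N-phenylbis(trifluoromethanesulfonimide), O=S(=O)(N(c1ccccc1)S(=O)(=O)C(F)(F)F)C(F)(F)F
Why: Kinetic deprotonation at the CH2 next to the carbonyl gives the cross-conjugated dienolate and O-sulfonylation gives the enol triflate (enolate triflation; no stereocentre).

**Step 4**
Reactants: 7 3-methylcyclopenta-1,3-dien-2-yl trifluoromethanesulfonate; 4 methyl (2S,3S)-3-formyl-2-methyl-6-oxoheptanoate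
Product: 10 (3S,4S,5S)-3-methyl-5-(3-methylcyclopenta-1,3-dien-2-yl)-4-(3-oxobutyl)oxolan-2-one, via silyl ether 8 (not isolated), via hydroxy ester 9 (not isolated)
Conditions: CrCl2 (10 mol %), (R)-L (12 mol %), NiCl2(dmp) (2 mol %), Mn, Me3SiCl, LiCl, MeCN, 23 °C; then PPTS, MeOH, 23 °C
Reagents that add atoms: none
Why: Nozaki–Hiyama–Kishi coupling in which zerovalent nickel inserts into the dienyl C–OTf bond, the dienyl group passes to chromium and adds only to the aldehyde (the ketone is untouched), the sulfonamide-bound chromium sets C6 (S) under catalyst control, and acid-induced lactonization with retention gives the 4,5-trans lactone.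

**Step 5**
Reactants: 10 (3S,4S,5S)-3-methyl-5-(3-methylcyclopenta-1,3-dien-2-yl)-4-(3-oxobutyl)oxolan-2-one
Product: 11 (3S,3aS,6S,6aR,9bS)-6-hydroxy-3,6,9-trimethyl-3a,4,5,6,6a,9b-hexahydroazuleno[4,5-b]furan-2(3H)-one
Conditions: Me2AlCl (2 equiv), CH2Cl2, −78 °C; Et3N then aqueous KNaC4H4O6 at −78 °C
Reagents that add atoms: none
Why: Proposed new method: Me2AlCl activates the methyl ketone, the unsubstituted diene terminus C1 attacks it through a chair-like seven-membered transition state (Prins-type, stepwise carbonyl-ene) and the allyl cation is quenched by loss of a C2 proton to the aluminium-bound methyl (methane), giving the 2,4-diene with C1 (R) and C10 (S) because the tether anchored at C7 reaches only the face of C1 that puts H1 cis to H7 and the C10 methyl sits pseudo-equatorial with the aluminium-bound oxygen turned toward C2; the closest known reaction type is the Me2AlCl-promoted intramolecular carbonyl-ene (Prins) cyclization of unsaturated ketones, not yet shown with a cyclopentadiene as the alkene partner.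

**Step 6**
Reactants: 7 3-methylcyclopenta-1,3-dien-2-yl trifluoromethanesulfonate; 4 methyl (2S,3S)-3-formyl-2-methyl-6-oxoheptanoate
Product: 14 (3S,4S,5R)-3-methyl-5-(3-methylcyclopenta-1,3-dien-2-yl)-4-(3-oxobutyl)oxolan-2-one, via silyl ether 12 (not isolated), via hydroxy ester 13 (not isolated)
Conditions: CrCl2 (10 mol %), (S)-L (12 mol %), NiCl2(dmp) (2 mol %), Mn, Me3SiCl, LiCl, MeCN, 23 °C; then PPTS, MeOH, 23 °C
Reagents that add atoms: none
Why: The same Nozaki–Hiyama–Kishi coupling with the enantiomeric ligand delivers the dienyl group to the other aldehyde face, setting C6 (R) under catalyst control, and lactonization with retention gives the 4,5-cis lactone.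

**Step 7**
Reactants: 14 (3S,4S,5R)-3-methyl-5-(3-methylcyclopenta-1,3-dien-2-yl)-4-(3-oxobutyl)oxolan-2-one
Product: 15 (3S,3aS,6S,6aR,9bR)-6-hydroxy-3,6,9-trimethyl-3a,4,5,6,6a,9b-hexahydroazuleno[4,5-b]furan-2(3H)-one
Conditions: Me2AlCl (2 equiv), CH2Cl2, −78 °C; Et3N then aqueous KNaC4H4O6 at −78 °C
Reagents that add atoms: none
Why: Proposed new method: the same Me2AlCl-promoted Prins-type attack of diene terminus C1 on the activated methyl ketone followed by loss of a C2 proton as methane, with C1 (R) and C10 (S) again dictated by the C7-anchored tether and the pseudo-equatorial methyl in the chair-like seven-membered transition state; the closest known reaction type is the Me2AlCl-promoted intramolecular carbonyl-ene (Prins) cyclization of unsaturated ketones, not yet shown with a cyclopentadiene.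

**Step 8**
Reactants: 11 (3S,3aS,6S,6aR,9bS)-6-hydroxy-3,6,9-trimethyl-3a,4,5,6,6a,9b-hexahydroazuleno[4,5-b]furan-2(3H)-one; 15 (3S,3aS,6S,6aR,9bR)-6-hydroxy-3,6,9-trimethyl-3a,4,5,6,6a,9b-hexahydroazuleno[4,5-b]furan-2(3H)-one
Product: 16 (1R,2R,5R,8S,9S,12S,13R,14S,15S,16R,17S,20S,21S,24S)-12,17-dihydroxy-3,8,12,17,21,25-hexamethyl-6,23-dioxaheptacyclo[13.9.2.0(1,16).0(2,14).0(4,13).0(5,9).0(20,24)]hexacosa-3,25-diene-7,22-dione
Conditions: 11 (1 equiv) added slowly to 15 (3 equiv), 3 M in toluene, 25 °C, dark, argon, 10 d; excess 15 recovered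
Reagents that add atoms: none
Why: Proposed new method: a role-selective Diels–Alder cross-dimerization in which 11 is the better diene because its C6–O bond lies on the reacting face and leaves the C6–H bond anti to the forming C5–C3′ bond, whereas in 15 the C6′–O bond would be anti to a bond forming at C5′ and so deactivates it as a diene but not as a dienophile at C2′=C3′, both partners reacting endo on the face anti to the C10 side chain to form C2–C2′ and C5–C3′ and the four new stereocentres; the closest known reaction type is the thermal Diels–Alder dimerization of 5-substituted cyclopentadienes (biomimetic guaianolide dimerization), not yet shown as a cross-dimerization of two diastereomers with assigned roles.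

**Compound list**
1 | methyl methacrylate | C=C(C)C(=O)OC | starting material
2 | methyl (2S)-2-methyl-4-oxobutanoate | COC(=O)[C@@H](C)CC=O | intermediate
3 | methyl vinyl ketone (but-3-en-2-one) | CC(=O)C=C | starting material
4 | methyl (2S,3S)-3-formyl-2-methyl-6-oxoheptanoate | COC(=O)[C@@H](C)[C@@H](C=O)CCC(C)=O | intermediate
5 | 2-methylcyclopent-2-en-1-one | CC1=CCCC1=O | starting material
6 | lithium 3-methylcyclopenta-1,3-dien-2-olate | [Li]OC1=CCC=C1C | intermediate
7 | 3-methylcyclopenta-1,3-dien-2-yl trifluoromethanesulfonate | CC1=CCC=C1OS(=O)(=O)C(F)(F)F | intermediate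
8 | methyl (2S,3S)-2-methyl-3-[(S)-(3-methylcyclopenta-1,3-dien-2-yl)(trimethylsilyloxy)methyl]-6-oxoheptanoate | COC(=O)[C@@H](C)[C@@H]([C@H](O[Si](C)(C)C)C1=CCC=C1C)CCC(C)=O | intermediate
9 | methyl (2S,3S)-3-[(S)-hydroxy(3-methylcyclopenta-1,3-dien-2-yl)methyl]-2-methyl-6-oxoheptanoate | COC(=O)[C@@H](C)[C@@H]([C@H](O)C1=CCC=C1C)CCC(C)=O | intermediate
10 | (3S,4S,5S)-3-methyl-5-(3-methylcyclopenta-1,3-dien-2-yl)-4-(3-oxobutyl)oxolan-2-one | CC1=CCC=C1[C@H]2OC(=O)[C@@H](C)[C@@H]2CCC(C)=O | intermediate
11 | (3S,3aS,6S,6aR,9bS)-6-hydroxy-3,6,9-trimethyl-3a,4,5,6,6a,9b-hexahydroazuleno[4,5-b]furan-2(3H)-one (trans-lactone monomer) | CC1=C2[C@H]3OC(=O)[C@@H](C)[C@@H]3CC[C@](C)(O)[C@@H]2C=C1 | intermediate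
12 | methyl (2S,3S)-2-methyl-3-[(R)-(3-methylcyclopenta-1,3-dien-2-yl)(trimethylsilyloxy)methyl]-6-oxoheptanoate | COC(=O)[C@@H](C)[C@@H]([C@@H](O[Si](C)(C)C)C1=CCC=C1C)CCC(C)=O | intermediate
13 | methyl (2S,3S)-3-[(R)-hydroxy(3-methylcyclopenta-1,3-dien-2-yl)methyl]-2-methyl-6-oxoheptanoate | COC(=O)[C@@H](C)[C@@H]([C@@H](O)C1=CCC=C1C)CCC(C)=O | intermediate
14 | (3S,4S,5R)-3-methyl-5-(3-methylcyclopenta-1,3-dien-2-yl)-4-(3-oxobutyl)oxolan-2-one | CC1=CCC=C1[C@@H]2OC(=O)[C@@H](C)[C@@H]2CCC(C)=O | intermediate
15 | (3S,3aS,6S,6aR,9bR)-6-hydroxy-3,6,9-trimethyl-3a,4,5,6,6a,9b-hexahydroazuleno[4,5-b]furan-2(3H)-one (cis-lactone monomer) | CC1=C2[C@@H]3OC(=O)[C@@H](C)[C@@H]3CC[C@](C)(O)[C@@H]2C=C1 | intermediate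
16 | (1R,2R,5R,8S,9S,12S,13R,14S,15S,16R,17S,20S,21S,24S)-12,17-dihydroxy-3,8,12,17,21,25-hexamethyl-6,23-dioxaheptacyclo[13.9.2.0(1,16).0(2,14).0(4,13).0(5,9).0(20,24)]hexacosa-3,25-diene-7,22-dione | CC1=C[C@@H]2[C@H]3[C@H](C(C)=C4[C@@H]5OC(=O)[C@@H](C)[C@@H]5CC[C@](C)(O)[C@@H]43)[C@@]13[C@@H]2[C@@](C)(O)CC[C@H]1[C@H](C)C(=O)O[C@@H]13 | target

**Total step count:** 8
**Longest linear sequence:** 5 (steps 1, 2, 4, 5, 8; equally 1, 2, 6, 7, 8)

**Three steps most likely to fail**

Step 5 (and its twin, step 7), proposed new method. It can fail by ionization of the new tertiary alcohol or the allylic lactone toward fulvene-type products, by a 1,5-hydrogen shift in 10 before cyclization, or by giving the wrong C1/C10 diastereomer. The fallback uses known reactions and reverses the order of the two ring-forming bonds; it sets out from 4 and 5 and comes back at 11. Aldehyde-selective acetalization of 4 (HC(OMe)3, CeCl3·7H2O, MeOH) gives methyl (2S,3S)-3-(dimethoxymethyl)-2-methyl-6-oxoheptanoate F2. Aldol addition of lithium dienolate 6 (from 5, LiN(iPr)2, THF, −78 °C) to the ketone of F2, with Me3SiCl quench, gives methyl (2S,3S,6S)-3-(dimethoxymethyl)-2-methyl-6-[(1S)-3-methyl-2-oxocyclopent-3-en-1-yl]-6-(trimethylsilyloxy)heptanoate F3; this aldol is poorly selective, so F3 is separated from its C1/C10 isomers. Gamma-enolization and triflation (KN(SiMe3)2, PhNTf2) give methyl (2S,3S,6S)-3-(dimethoxymethyl)-2-methyl-6-[(1S)-3-methyl-2-(trifluoromethylsulfonyloxy)cyclopenta-2,4-dien-1-yl]-6-(trimethylsilyloxy)heptanoate F4. LiBF4 in wet MeCN frees methyl (2S,3S,6S)-3-formyl-2-methyl-6-[(1S)-3-methyl-2-(trifluoromethylsulfonyloxy)cyclopenta-2,4-dien-1-yl]-6-(trimethylsilyloxy)heptanoate F5. Intramolecular Ni/Cr coupling under the step 4 conditions, with L used here as whichever enantiomer delivers C6 (S), closes the seven-membered ring to methyl (2S)-2-[(4S,5S,8S,8aR)-3,8-dimethyl-4,8-bis(trimethylsilyloxy)-4,5,6,7,8,8a-hexahydroazulen-5-yl]propanoate F6, and PPTS in MeOH removes both silyl groups and lactonizes to 11. With the enantiomer of L chosen for C6 (R) in the ring closure, the same sequence ends at 15.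

Step 8, proposed new method. The diene/dienophile preference may be too small, giving the homodimer of 11 and role-reversed adducts alongside 16. The fallback uses known chemistry; it sets out from 11 and comes back at 16. Compound 11 alone (neat, 25 °C, dark, 10 d) undergoes the biomimetic Diels–Alder homodimerization to the all-trans dimer (1R,2R,5S,8S,9S,12S,13R,14S,15S,16R,17S,20S,21S,24S)-12,17-dihydroxy-3,8,12,17,21,25-hexamethyl-6,23-dioxaheptacyclo[13.9.2.0(1,16).0(2,14).0(4,13).0(5,9).0(20,24)]hexacosa-3,25-diene-7,22-dione F7. LiOH in THF/H2O followed by cold acidification to pH 4 opens both lactones to the absinthin bis(seco acid) (6,6′-dihydroxy-12,12′-dioic acid, other centres as in the dimer) F8. Mitsunobu lactonization (PPh3, DIAD, THF, −20 to 0 °C) then inverts the allylic C6′ carbinol by SN2 displacement, while the neopentyl C6 carbinol, which cannot be displaced, recloses with retention through the acyloxyphosphonium pathway, giving 16. The same two steps also convert any homodimer formed in step 8 into 16.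

Step 4 (and its twin, step 6). The dienyl triflate is labile (dimerization, 1,5-hydrogen shift), and catalyst control at C6 may be incomplete against the Felkin bias of the branched aldehyde. The fallback replaces the Ni/Cr coupling by a boron-based carbonyl addition; it sets out from 7 and comes back at 10. Borylation of 7 (bis(pinacolato)diboron, PdCl2(PPh3)2, PPh3, KOPh, toluene, 50 °C) gives 4,4,5,5-tetramethyl-2-(3-methylcyclopenta-1,3-dien-2-yl)-1,3,2-dioxaborolane F1. Rhodium-catalysed, aldehyde-selective 1,2-addition of F1 to 4 ([RhCl(C2H4)2]2, chiral diene ligand, KOH, dioxane/H2O) gives hydroxy ester 9 together with its C6 epimer 13, and PPTS closes the lactones 10 and 14. The two lactones are separated by chromatography, and both are needed, so incomplete selectivity costs no material.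

**Further compounds**
F1 | step 4 | 4,4,5,5-tetramethyl-2-(3-methylcyclopenta-1,3-dien-2-yl)-1,3,2-dioxaborolane | CC1=CCC=C1B1OC(C)(C)C(C)(C)O1
F2 | step 5 | methyl (2S,3S)-3-(dimethoxymethyl)-2-methyl-6-oxoheptanoate | COC(=O)[C@@H](C)[C@@H](C(OC)OC)CCC(C)=O
F3 | step 5 | methyl (2S,3S,6S)-3-(dimethoxymethyl)-2-methyl-6-[(1S)-3-methyl-2-oxocyclopent-3-en-1-yl]-6-(trimethylsilyloxy)heptanoate | COC(=O)[C@@H](C)[C@@H](C(OC)OC)CC[C@](C)(O[Si](C)(C)C)[C@@H]1CC=C(C)C1=O
F4 | step 5 | methyl (2S,3S,6S)-3-(dimethoxymethyl)-2-methyl-6-[(1S)-3-methyl-2-(trifluoromethylsulfonyloxy)cyclopenta-2,4-dien-1-yl]-6-(trimethylsilyloxy)heptanoate | COC(=O)[C@@H](C)[C@@H](C(OC)OC)CC[C@](C)(O[Si](C)(C)C)[C@@H]1C=CC(C)=C1OS(=O)(=O)C(F)(F)F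
F5 | step 5 | methyl (2S,3S,6S)-3-formyl-2-methyl-6-[(1S)-3-methyl-2-(trifluoromethylsulfonyloxy)cyclopenta-2,4-dien-1-yl]-6-(trimethylsilyloxy)heptanoate | COC(=O)[C@@H](C)[C@@H](C=O)CC[C@](C)(O[Si](C)(C)C)[C@@H]1C=CC(C)=C1OS(=O)(=O)C(F)(F)F
F6 | step 5 | methyl (2S)-2-[(4S,5S,8S,8aR)-3,8-dimethyl-4,8-bis(trimethylsilyloxy)-4,5,6,7,8,8a-hexahydroazulen-5-yl]propanoate | CC1=C2[C@@H](O[Si](C)(C)C)[C@H]([C@H](C)C(=O)OC)CC[C@](C)(O[Si](C)(C)C)[C@@H]2C=C1
F7 | step 8 | (1R,2R,5S,8S,9S,12S,13R,14S,15S,16R,17S,20S,21S,24S)-12,17-dihydroxy-3,8,12,17,21,25-hexamethyl-6,23-dioxaheptacyclo[13.9.2.0(1,16).0(2,14).0(4,13).0(5,9).0(20,24)]hexacosa-3,25-diene-7,22-dione (all-trans dimer) | CC1=C[C@@H]2[C@H]3[C@H](C(C)=C4[C@H]5OC(=O)[C@@H](C)[C@@H]5CC[C@](C)(O)[C@@H]43)[C@@]13[C@@H]2[C@@](C)(O)CC[C@H]1[C@H](C)C(=O)O[C@@H]13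
F8 | step 8 | bis(seco acid) of the all-trans dimer (6,6′-dihydroxy-12,12′-dioic acid, both lactones opened) | CC1=C[C@@H]2[C@H]3[C@H](C(C)=C4[C@@H](O)[C@H]([C@H](C)C(=O)O)CC[C@](C)(O)[C@@H]43)[C@@]13[C@@H]2[C@@](C)(O)CC[C@@H]([C@H](C)C(=O)O)[C@@H]3O
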